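The leftover of the charge is what target has to work on in the grey run once 62.8% of homo dimer and 4.3% of target stand at 1.33 h.

common to all: free catalyst 100 µM
- grey: substrate 0.010 M; partner 0.012 M; added ligand 81 µM; run made earlier
- ochre: substrate 0.010 M; partner 0.012 M; added ligand 120 µM; run made earlier
- south-east: substrate 0.010 M; partner 0.0120 M (in portions, 4, over 12 h); added ligand 81 µM; first portion at the start, last at 12 h; time 15 h
- east: substrate 0.010 M; partner 0.0120 M (fed, over 12 h); added ligand 81 µM; all else is in the flask from the start; the feed brings no volume worth counting; time 15 h
- north: substrate 0.010 M (fed, over 3.0 h); partner 0.0120 M; added ligand 81 µM; all else is in the flask from the start; the feed brings no volume worth counting; time 15 h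
- south-west: substrate 0.010 M; partner 0.0120 M; added ligand 81 µM; everything together at the start; time 15 h
- west: substrate 0.010 M (fed, over 12 h); partner 0.0120 M; added ligand 81 µM; all else is in the flask from the start; the feed brings no volume worth counting; time 15 h

| run | time / h | target / % | homo dimer / % |
|---|---|---|---|
| grey | 1.33 | 4.3 | 62.8 |
| grey | 2.50 | 7.6 | 66.6 |
| grey | 4.00 | 10.0 | 70.7 |
| grey | 8.00 | 15.1 | 75.4 |
| grey | 15.0 | 17.7 | 77.3 |
| ochre | 0.250 | 0.1 | 41.8 |
| ochre | 0.417 | 1.6 | 50.6 |
| ochre | 0.833 | 2.5 | 60.2 |
| ochre | 1.50 | 4.0 | 64.1 |
| ochre | 3.00 | 6.9 | 68.9 |

(each reading ± 0.5 percentage points)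

- the best flask by share of target in target plus homo dimer; "all alike" if 1.5 percentage points covers them all (south-east / east / north / south-west / west / all alike)
- share of target in target plus homo dimer at the end, south-east
- share of target in target plus homo dimer at the end, east
- share of target in target plus homo dimer at the end, north
- share of target in target plus homo dimer at the end, south-west
- share of target in target plus homo dimer at the end, west

- in percentages every species weighs as the substrate in it: one homo dimer counts as two

From 1.33 h to 4.00 h target in the grey run climbs by 0.0213 h⁻¹ of the charge, the early target speed. The ochre run, with 120 µM of added ligand against 81 µM, reads 6.9% of target at 3.00 h, below the 7.6% of the grey run at the earlier 2.50 h, and each reading scatters by 0.5 percentage points. Within the grey run the speed is down to 0.00371 h⁻¹ from 8.00 h to 15.0 h, a factor of 5.74. Held for 15 h, the early speed gives 31.9%, but the grey run reads 17.7%, so the accumulated slowing costs a factor of 1.81. The south-west flask repeats the grey recipe, and its selectivity, the share of target in target plus homo dimer, reads 18.6%.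

The west feed brings 0.0833 h⁻¹ of the charge over 12 h, and target at the early speed draws a quarter of it, 25.6%. This part of a steady feed that target can take up, speed times feed time, is the capture ratio. If the speed holds through the feed and the rest ends as homo dimer, the west share stands near that ratio, higher than south-west.

The forecast names west as best, reading in the earlier runs “a fast early burst of homo dimer” and expecting a slow feed of substrate to avoid it. It gives west 35% (range 28% to 43%), north 27%, south-west 18.6%, south-east 11.5% and east 10%. Its west figure stands higher than the capture ratio.

West comes out highest at 25.0%, with north 21.9%, south-west 19.3%, south-east 11.6% and east 10.7%.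

    2 substrate → homo dimer (k = 0.0580 L mol⁻¹ s⁻¹)
    substrate + free catalyst ⇌ free catalyst + open intermediate (K = 1.60, k = 4.10 L mol⁻¹ s⁻¹)
    free catalyst + added ligand ⇌ idle complex (K = 31000 L mol⁻¹, k = 2.50 L mol⁻¹ s⁻¹)
    partner + catalyst intermediate → free catalyst + target (k = 0.680 L mol⁻¹ s⁻¹)
    free catalyst + open intermediate ⇌ catalyst intermediate (K = 110 L mol⁻¹, k = 12.0 L mol⁻¹ s⁻¹)

At 15.0 h the west flask holds 21.1% of target and 63.5% of homo dimer, beside 9.81% of open intermediate and 5.47% of substrate. The capture ratio, 25.6%, taken in proportion to partner for the west flask with 0.0030 M of partner, gives 6.40%; that flask ends with 6.53% of target and a share of 8.27%.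

The data were generated by integration from invented constants, and the scatter is random.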